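## Structural features

Garcinisidone D is a depsidone: ring A and ring B are joined by a diaryl ether oxygen and by an ester, and these two links close a seven-membered 1,4-dioxepin-5-one between the rings. Ring A is a hexasubstituted phloroglucinol carboxylate. Its positions are called A1 (3-methylbut-2-enyl), A2 (hydroxyl hydrogen-bonded to the lactone carbonyl), A3 (lactone carbonyl), A4 (ether oxygen), A5 (CH= carbon of a fused 2,2-dimethyl-2H-pyran) and A6 (oxygen of that pyran). Ring B is a 1,2,4,5-tetraoxygenated benzene: B1 (ether oxygen), B2 (H), B3 (free hydroxyl), B4 (oxygen of a second dimethylpyran), B5 (its CH= carbon) and B6 (ester oxygen). There is no stereocentre, so no stereocentres stand next to each other and the task is purely constitution and regiochemistry. The fragile groups are the prenyl and chromene olefins (acid, peracid; the prenyl group can cyclise onto a free neighbouring phenol), the aryl ester lactone (nucleophiles, amines) and the electron-rich rings (oxidation). The real difficulty is ring A with six different substituents in fixed order, the seven-membered ring between two crowded arenes, and the need to tell four ring B oxygens apart. The key step exploits that A4–A5, A3–A2 and A6–A1 are three two-carbon units each bearing one oxygen, that is, three ynol-type alkynes in head-to-tail order. The oxygen on A4 and the carbonyl on A3 are already linked through B1 and B6, so two of the alkynes can hang from ring B.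

## Logic of the disconnections

**24 from 23.** The O–ethyl bond at A2 and the O–CH2 bond of the acetal at B3 are cut. Both phenols must be masked while organolithiums, alkynes and the rhodium catalyst are in play; the ethyl group is what the cheapest ynol ether brings, and the acetal tolerates base. Nothing is gained in skeleton, but deprotection becomes the only task of the last step. The forward step must cleave an aryl ethyl ether beside a prenyl group, two chromenes and an aryl ester; the ether sits next to the lactone carbonyl, where a chelating Lewis acid can find it.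

**23 from 22, and 22 from 21 and 3.** The A5–CH= bond and then the A6 O–C(CH3)2 bond of the ring A pyran are cut. This pyran is left out of the cycloaddition because A5 must be the CH of a terminal alkyne and A6 arrives silylated. The third alkyne thereby stays a simple one. The forward closure must find A5, which is the only free position next to the A6 oxygen because A1 already bears the prenyl group.

**21 from 20.** The O–Si bond at A6 is cut. A bulky silyl group is needed on the third alkyne both for its stability and for regiocontrol. Its removal must not open the lactone, so buffered fluoride is required.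

**20 from 16 and 19.** Three ring A bonds are cut: A3–A4, A5–A6 and A1–A2. This removes ring A and the seven-membered ring in one operation and leaves ring B with two alkynes on its neighbouring oxygens plus one free alkyne. The forward step must close a seven-membered ring during metallacycle formation and must orient 19 so that its silyloxy carbon meets A5.

**19 from 17.** The alkyne C–C bond and the O–Si bond are cut, tracing the ynol ether to an ester with one carbon fewer. The forward homologation must outrun enolisation of a β,γ-unsaturated ester.

**16 from 9 and 12.** The acyl–oxygen bond at B6 is cut, and the ethynyl ether at B1 is traced to its dichlorovinyl precursor. The ester cannot be present when the alkyne is unmasked with an alkyllithium, so both events are placed in one flask: alkyne first, acylation second. The demand is that the phenoxide next to an ynol ether is acylated before it can add to that ynol ether.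

**12 from 10.** The C–CO2 bond is cut. The acid is kept as a salt, since the free acid would add to its own ynol ether.

**9 from 8.** The B5–CH= bond of the ring B pyran is cut. The pyran oxygen is already in place as a propargylic ether, so a metal-catalysed hydroarylation cannot use the wrong oxygen, which a thermal route through a free B6 hydroxyl could.

**8 from 6.** The B6–O bond is traced back to a B6–CHO bond. The formyl carbon is a latent oxygen that keeps B6 silent while B1 is functionalised. The oxidation uses a peracid and therefore has to come before any electron-rich olefin exists.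

**6 from 4 and 5.** The B1 O–vinyl bond is cut. In 4 the B1 hydroxyl is the only one left, so no selectivity is asked of the forward step.

**4 from 2 and 3.** The B4 O–C(CH3)2 bond is cut. The forward alkylation must take the free hydroxyl and leave the one hydrogen-bonded to the aldehyde.

**2 from 1.** The B3 O–CH2 bond is cut. Ring B has four oxygens, so a trihydroxybenzene such as benzene-1,2,4-triol would be one oxygen short and would need an unguided late hydroxylation. In 1 the fourth oxygen is present as the formyl carbon, and the three hydroxyls differ in acidity (para to CHO, then meta, then chelated ortho) in the order in which B3, B4 and B1 have to be addressed.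

## Other disconnections considered

**Alternative 1:** The cut is the B6–B1 bond of ring B. In the forward step the cyclobutenone A1, which carries complete ring A as an aryl vinyl ether, is heated. The four-membered ring opens to a dienylketene, which closes to the hydroquinone diaryl ether A2.
- In its favour: the cascade is purely thermal and belongs to a well-established class of cyclobutenone ring expansions. The ring B oxygen pattern is dictated by the cyclobutenone. The B6 and B3 hydroxyls appear unprotected, and only the B6 hydroxyl can reach the ester.
- Against it here: ring A, the hard part, must be complete beforehand and must be carried through an organometallic addition beside its methyl ester. Ring B arrives as a chroman and needs dehydrogenation next to a prenyl group. A2 is an air-sensitive hydroquinone. The lactone must then be closed onto a di-ortho-substituted methyl ester.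
- Comparison: structurally it builds the easier ring, whereas the chosen plan builds ring A and the seven-membered ring together. Mechanistically it is the better of the two in precedent, since the chosen rhodium step is untested. In step count it is expected to be longer, because hexasubstituted ring A needs its own multistep synthesis.

**Alternative 2:** The cuts are the A5–CH and A6 O–C bonds and the B5–CH and B4 O–C bonds. In the forward step the depsidone A3 condenses with two equivalents of 3-methylbut-2-enal to give A4.
- In its favour: the reaction type is known, and both positions are fixed by blocked neighbours (A1 prenyl, B3 oxygen). The acid-sensitive chromenes are introduced last. On end-game brevity and on handling of fragile groups it is the equal or the better of the chosen plan.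
- Against it here: it does not solve the core. A3 still contains hexasubstituted ring A, the prenyl group and the seven-membered ring. The amine catalysts usual for this condensation threaten the aryl ester, and both phenols are poor nucleophiles.
- Comparison: structurally it addresses the periphery and not the core. Mechanistically it is safer. In step count it saves about one step at the end and adds the unsolved synthesis of A3. The chosen plan uses the same logic for the ring A pyran only.

**Alternative 3:** The cuts are the A4–O ether bond and the A3–CO2H bond. In the forward step fluoride releases the ring A aryne from silyl triflate A5 under CO2. Phenoxide A6 adds at A4 and the aryl anion at A3 is carboxylated, giving A7.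
- In its favour: two complete halves are joined late. The addition is matched, since the nucleophile should go to the aryne carbon remote from the A2 alkoxy group. The seven-membered ring then closes by lactonisation, which is better precedented than the rhodium closure; on that point it is the better plan.
- Against it here: carboxylation must outrun protonation of a crowded aryl anion. A flanked phenoxide must add to a flanked aryne. A5 is a fully substituted silyl triflate that is long to make. The three acetals of A7 cannot be told apart, so lactonisation must be done with other phenols free.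
- Comparison: structurally it forms two bonds at ring A but not ring A itself. Mechanistically it is about as unproven for such substrates as the chosen step. In step count it is expected to be longer, because two fully substituted arenes are needed.

Key step: step 9

Assumption: the dioxepinone ring of 20 is taken to invert freely at room temperature, so 20 has no stable element of chirality and racemic BINAP suffices.

## Route

Step 1
Reactants: 1 2,4,5-trihydroxybenzaldehyde
Product: 2 2,5-dihydroxy-4-(methoxymethoxy)benzaldehyde
Conditions: MOMCl (1.0 equiv), K2CO3 (1.0 equiv), acetone, 0 °C to rt, argon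
Reagents that add atoms: chloromethyl methyl ether, COCCl
Why: The 4-hydroxyl is para to the formyl group, hence the most acidic, and with one equivalent of base it should be the phenoxide that undergoes Williamson alkylation, as known for 2,4- and 3,4-dihydroxybenzaldehydes. Argon is needed because the 2,5-dihydroxy pattern is a hydroquinone.

Step 2
Reactants: 2 2,5-dihydroxy-4-(methoxymethoxy)benzaldehyde; 3 3-chloro-3-methylbut-1-yne
Product: 4 2-hydroxy-4-(methoxymethoxy)-5-[(2-methylbut-3-yn-2-yl)oxy]benzaldehyde
Conditions: K2CO3, KI (cat.), CuI (cat.), acetone, 50 °C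
Reagents that add atoms: none
Why: Copper-catalysed propargylic etherification (monovalent copper acetylide, then attack of the phenoxide) should take the free 5-hydroxyl, because the 2-hydroxyl is tied up in a hydrogen bond to the aldehyde and is the poorer nucleophile. The temperature stays below that of the propargyl Claisen rearrangement.

Step 3
Reactants: 4 2-hydroxy-4-(methoxymethoxy)-5-[(2-methylbut-3-yn-2-yl)oxy]benzaldehyde; 5 trichloroethylene
Product: 6 2-{[(E)-1,2-dichloroethenyl]oxy}-4-(methoxymethoxy)-5-[(2-methylbut-3-yn-2-yl)oxy]benzaldehyde
Conditions: K2CO3, DMF, 65 °C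
Reagents that add atoms: none
Why: Base converts trichloroethylene into dichloroacetylene, to which the only remaining phenoxide adds in anti fashion to give the (E)-dichlorovinyl ether, the standard precursor of an aryl ethynyl ether. No selectivity is required.

Step 4
Reactants: 6 2-{[(E)-1,2-dichloroethenyl]oxy}-4-(methoxymethoxy)-5-[(2-methylbut-3-yn-2-yl)oxy]benzaldehyde
Product: 8 2-{[(E)-1,2-dichloroethenyl]oxy}-4-(methoxymethoxy)-5-[(2-methylbut-3-yn-2-yl)oxy]phenol, via aryl formate 7 (not isolated)
Conditions: mCPBA, CH2Cl2, 0 °C to rt; then K2CO3 (cat.), MeOH, 0 °C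
Reagents that add atoms: 3-chloroperbenzoic acid, OOC(=O)c1cccc(Cl)c1
Why: Baeyer–Villiger oxidation: the electron-rich aryl group migrates in preference to hydrogen, and the formate is methanolysed, so the formyl carbon becomes the B6 oxygen. The peracid is used before any electron-rich olefin exists; the alkyne and the chlorine-deactivated vinyl ether should be slow to react.

Step 5
Reactants: 8 2-{[(E)-1,2-dichloroethenyl]oxy}-4-(methoxymethoxy)-5-[(2-methylbut-3-yn-2-yl)oxy]phenol
Product: 9 6-{[(E)-1,2-dichloroethenyl]oxy}-8-(methoxymethoxy)-2,2-dimethyl-2H-chromen-5-ol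
Conditions: Ph3PAuNTf2 (3 mol%), CH2Cl2, rt
Reagents that add atoms: none
Why: Cationic monovalent gold activates the terminal alkyne for 6-endo-dig hydroarylation by the only free carbon next to the propargylic ether oxygen, a known route to 2,2-dimethyl-2H-chromenes. Because the O–C bond is already in place, the free hydroxyl on the other side cannot become the pyran oxygen.

Step 6
Reactants: 10 ethoxyacetylene
Product: 12 lithium 3-ethoxyprop-2-ynoate, via lithium ethoxyacetylide 11 (not isolated)
Conditions: n-BuLi, THF, −78 °C; CO2, −78 to 0 °C; evaporation
Reagents that add atoms: carbon dioxide, O=C=O; n-butyllithium, [Li]CCCC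
Why: Deprotonation of the terminal ynol ether and carboxylation of the acetylide. The product is kept as its lithium salt because the free alkoxypropiolic acid would add to its own ynol ether.

Step 7
Reactants: 9 6-{[(E)-1,2-dichloroethenyl]oxy}-8-(methoxymethoxy)-2,2-dimethyl-2H-chromen-5-ol; 12 lithium 3-ethoxyprop-2-ynoate
Product: 16 6-(ethynyloxy)-8-(methoxymethoxy)-2,2-dimethyl-2H-chromen-5-yl 3-ethoxyprop-2-ynoate, via dilithio alkynyl ether 13 (not isolated), via lithium phenoxide 14 (not isolated), via mixed anhydride 15 (not isolated)
Conditions: 9, n-BuLi (3.1 equiv), THF, −78 to −40 °C; 2,6-di-tert-butyl-4-methylphenol (1.2 equiv), −78 °C; then 15 (from 12 and 2,4,6-trichlorobenzoyl chloride, THF, 0 °C), −78 to −20 °C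
Reagents that add atoms: none
Why: n-BuLi deprotonates the phenol and converts the dichlorovinyl ether into the lithium alkynyl ether by elimination and chlorine–lithium exchange. The hindered phenol then protonates only the acetylide carbon, and the remaining lithium phenoxide is acylated cold at the unhindered carbonyl of a Yamaguchi-type mixed anhydride. The ortho-hydroxyaryl ethynyl ether is thus never isolated, and no nucleophilic amine that could add to either alkyne is present.

Step 8
Reactants: 17 ethyl 4-methylpent-3-enoate
Product: 19 triisopropyl[(5-methylhex-4-en-1-yn-1-yl)oxy]silane, via lithium ynolate 18 (not isolated)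
Conditions: CH2Br2, lithium 2,2,6,6-tetramethylpiperidide, THF, −78 °C; LiN(SiMe3)2; n-BuLi, −78 to −20 °C; i-Pr3SiCl, −78 °C to rt
Reagents that add atoms: dibromomethane, BrCBr; chlorotriisopropylsilane, CC(C)[Si](Cl)(C(C)C)C(C)C
Why: Kowalski homologation: dibromomethyllithium adds to the ester, and the dibromoketone enolate undergoes bromine–lithium exchange and a 1,2-shift to the ynolate. The bulky silyl chloride traps the ynolate on oxygen.

Step 9
Reactants: 16 6-(ethynyloxy)-8-(methoxymethoxy)-2,2-dimethyl-2H-chromen-5-yl 3-ethoxyprop-2-ynoate; 19 triisopropyl[(5-methylhex-4-en-1-yn-1-yl)oxy]silane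
Product: 20 depsidone with A1 3-methylbut-2-enyl, A2 ethoxy, A5 H, A6 triisopropylsilyloxy, B3 methoxymethoxy and the dimethylpyran on B4/B5
Conditions: [Rh(cod)2]BF4 (10 mol%), rac-BINAP (10 mol%), H2 then argon, CH2Cl2, rt; 16 added over 6 h to 19 (3 equiv)
Reagents that add atoms: none
Why: Proposed new method: cationic monovalent rhodium with BINAP should bind both alkynes of 16 and undergo oxidative cyclisation to a rhodacyclopentadiene of trivalent rhodium in which the ester-bearing carbon (A3) is joined to the aryloxy-bearing carbon (A4); insertion of 19 into the less hindered Rh–CH bond and reductive elimination then give the arene. The closest known reaction type is the [Rh(cod)2]BF4–BINAP [2+2+2] cycloaddition of 1,6- and 1,7-diynes with monoalkynes, which accepts aryl ethynyl ethers and alkynoates; a five-atom tether and three oxygen-substituted alkynes lie beyond it. The seven-membered dioxepinone is closed by the A3–A4 bond as a ring fused to the rhodacycle, helped by the planar ortho-phenylene and ester units that hold the alkynes near each other, and ring A is closed as a six-membered carbocycle by the A5–A6 and A1–A2 bonds. No stereocentre is formed and the product is achiral. The selectivity that matters is the orientation of 19: its silyloxy carbon should bond to the unsubstituted carbon A5 and its prenyl-bearing carbon to the ethoxy carbon A2. This is favoured sterically by the i-Pr3Si group and electronically because each new bond then joins the nucleophilic β-carbon of one ynol ether to the oxygen-bearing carbon of the next. Slow addition of 16 to excess 19 is meant to suppress dimerisation of 16, and the internal olefins of the chromene and prenyl groups should be too hindered to compete with the alkynes.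

Step 10
Reactants: 20 depsidone with A2 ethoxy, A6 triisopropylsilyloxy and B3 methoxymethoxy
Product: 21 depsidone phenol with A1 3-methylbut-2-enyl, A2 ethoxy, A5 H, A6 hydroxyl, B3 methoxymethoxy and the ring B dimethylpyran
Conditions: n-Bu4NF, AcOH, THF, 0 °C
Reagents that add atoms: none
Why: Fluoride cleaves the aryl silyl ether. Acetic acid buffers the phenoxide so that the aryl ester lactone should not be opened.

Step 11
Reactants: 21 depsidone phenol with free A6 hydroxyl; 3 3-chloro-3-methylbut-1-yne
Product: 22 A6 (2-methylbut-3-yn-2-yl) ether of 21
Conditions: K2CO3, KI (cat.), CuI (cat.), acetone, 50 °C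
Reagents that add atoms: none
Why: The same copper-catalysed propargylic etherification as in step 2; the phenol para to the lactone carbonyl is acidic and is the only free hydroxyl. The conditions contain no nucleophile that could open the lactone.

Step 12
Reactants: 22 A6 (2-methylbut-3-yn-2-yl) ether of 21
Product: 23 A2-O-ethyl B3-O-(methoxymethyl) garcinisidone D
Conditions: Ph3PAuNTf2 (5 mol%), CH2Cl2, rt
Reagents that add atoms: none
Why: Gold-catalysed 6-endo-dig hydroarylation as in step 5. A5 is the only free position next to the ether oxygen and is activated by three ring oxygens, so the pyran can only close there.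

Step 13
Reactants: 23 A2-O-ethyl B3-O-(methoxymethyl) garcinisidone D
Product: 24 garcinisidone D
Conditions: BCl3 (4 equiv), CH2Cl2, −78 to −20 °C; then H2O
Reagents that add atoms: none
Why: BCl3 chelates between the lactone carbonyl and the neighbouring ethoxy oxygen and cleaves that ether, and it also cleaves the acetal at B3 (Lewis acid ether cleavage). The A2 oxygen stays bound to boron until the aqueous quench, which should keep it from adding to the adjacent prenyl olefin.

## Compound list

1 | 2,4,5-trihydroxybenzaldehyde | O=Cc1cc(O)c(O)cc1O | starting material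
2 | 2,5-dihydroxy-4-(methoxymethoxy)benzaldehyde | O=Cc1cc(O)c(OCOC)cc1O | intermediate
3 | 3-chloro-3-methylbut-1-yne | C#CC(C)(C)Cl | starting material
4 | 2-hydroxy-4-(methoxymethoxy)-5-[(2-methylbut-3-yn-2-yl)oxy]benzaldehyde | O=Cc1cc(OC(C)(C)C#C)c(OCOC)cc1O | intermediate
5 | trichloroethylene | ClC=C(Cl)Cl | starting material
6 | 2-{[(E)-1,2-dichloroethenyl]oxy}-4-(methoxymethoxy)-5-[(2-methylbut-3-yn-2-yl)oxy]benzaldehyde | O=Cc1cc(OC(C)(C)C#C)c(OCOC)cc1O/C(Cl)=C\Cl | intermediate
7 | 2-{[(E)-1,2-dichloroethenyl]oxy}-4-(methoxymethoxy)-5-[(2-methylbut-3-yn-2-yl)oxy]phenyl formate | O=COc1cc(OC(C)(C)C#C)c(OCOC)cc1O/C(Cl)=C\Cl | intermediate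
8 | 2-{[(E)-1,2-dichloroethenyl]oxy}-4-(methoxymethoxy)-5-[(2-methylbut-3-yn-2-yl)oxy]phenol | Oc1cc(OC(C)(C)C#C)c(OCOC)cc1O/C(Cl)=C\Cl | intermediate
9 | 6-{[(E)-1,2-dichloroethenyl]oxy}-8-(methoxymethoxy)-2,2-dimethyl-2H-chromen-5-ol | Oc1c2C=CC(C)(C)Oc2c(OCOC)cc1O/C(Cl)=C\Cl | intermediate
10 | ethoxyacetylene | CCOC#C | starting material
11 | lithium ethoxyacetylide | CCOC#C[Li] | intermediate
12 | lithium 3-ethoxyprop-2-ynoate | [Li+].[O-]C(=O)C#COCC | intermediate
13 | dilithium salt of 6-(ethynyloxy)-8-(methoxymethoxy)-2,2-dimethyl-2H-chromen-5-ol (phenoxide and acetylide) | [Li+].[O-]c1c2C=CC(C)(C)Oc2c(OCOC)cc1OC#C[Li] | intermediate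
14 | lithium 6-(ethynyloxy)-8-(methoxymethoxy)-2,2-dimethyl-2H-chromen-5-olate | [Li+].[O-]c1c2C=CC(C)(C)Oc2c(OCOC)cc1OC#C | intermediate
15 | 3-ethoxyprop-2-ynoic 2,4,6-trichlorobenzoic anhydride | CCOC#CC(=O)OC(=O)c1c(Cl)cc(Cl)cc1Cl | intermediate
16 | 6-(ethynyloxy)-8-(methoxymethoxy)-2,2-dimethyl-2H-chromen-5-yl 3-ethoxyprop-2-ynoate | C#COc1cc(OCOC)c2OC(C)(C)C=Cc2c1OC(=O)C#COCC | intermediate
17 | ethyl 4-methylpent-3-enoate | CCOC(=O)CC=C(C)C | starting material
18 | lithium 5-methylhex-4-en-1-yn-1-olate | [Li+].[O-]C#CCC=C(C)C | intermediate
19 | triisopropyl[(5-methylhex-4-en-1-yn-1-yl)oxy]silane | CC(C)=CCC#CO[Si](C(C)C)(C(C)C)C(C)C | intermediate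
20 | depsidone: A1 3-methylbut-2-enyl, A2 ethoxy, A5 H, A6 triisopropylsilyloxy, B3 methoxymethoxy, dimethylpyran on B4/B5 | CC(C)=CCc1c(OCC)c2c(cc1O[Si](C(C)C)(C(C)C)C(C)C)Oc1cc(OCOC)c3c(c1OC2=O)C=CC(C)(C)O3 | intermediate
21 | depsidone phenol: as 20 with A6 hydroxyl | CC(C)=CCc1c(OCC)c2c(cc1O)Oc1cc(OCOC)c3c(c1OC2=O)C=CC(C)(C)O3 | intermediate
22 | A6 (2-methylbut-3-yn-2-yl) ether of 21 | CC(C)=CCc1c(OCC)c2c(cc1OC(C)(C)C#C)Oc1cc(OCOC)c3c(c1OC2=O)C=CC(C)(C)O3 | intermediate
23 | A2-O-ethyl B3-O-(methoxymethyl) garcinisidone D | CC(C)=CCc1c(OCC)c2c(c3c1OC(C)(C)C=C3)Oc1cc(OCOC)c3c(c1OC2=O)C=CC(C)(C)O3 | intermediate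
24 | garcinisidone D | CC(C)=CCc1c(O)c2c(c3c1OC(C)(C)C=C3)Oc1cc(O)c3c(c1OC2=O)C=CC(C)(C)O3 | target

## Step count and least certain steps

Total: 13 steps. Longest linear sequence: 11 steps (steps 1 to 5, 7, 9 to 13).

**Step 9 (key step).** The most likely failure is that closure of the seven-membered ring at the rhodacycle stage is slower than intermolecular coupling of 19 with a single alkyne of 16, or than self-trimerisation of 19. Reversed insertion of 19 and acid-induced hydration of the ynol ethers are further risks. The fallback replaces the cycloaddition by a copper-mediated Ullmann ether synthesis and a lactonisation, sets out from 4 and returns at 24.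
- Heating 4 in xylene (propargyl Claisen rearrangement, hydrogen shift and oxa-6π closure, with the formyl group blocking the other side) should give 6-hydroxy-8-(methoxymethoxy)-2,2-dimethyl-2H-chromene-5-carbaldehyde F1.
- Ring A is made separately from methyl 2-bromo-4,6-dihydroxybenzoate F2 (assumed purchasable; otherwise it must first be prepared). F2 is C-prenylated between its hydroxyls (prenyl bromide, DBU) to methyl 6-bromo-2,4-dihydroxy-3-(3-methylbut-2-en-1-yl)benzoate F3.
- F3 is annulated with 3-methylbut-2-enal (ethylenediammonium diacetate, toluene, reflux) at the only free position next to its 4-hydroxyl, giving methyl 5-bromo-7-hydroxy-2,2-dimethyl-8-(3-methylbut-2-en-1-yl)-2H-chromene-6-carboxylate F4. Saponification (KOH, aqueous EtOH) gives 5-bromo-7-hydroxy-2,2-dimethyl-8-(3-methylbut-2-en-1-yl)-2H-chromene-6-carboxylic acid F5.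
- Ullmann coupling of F5 with the phenol of F1 (CuI, Cs2CO3, DMF, 110 °C) should give the diaryl ether acid F6. The regiochemistry is unambiguous because B6 is still a formyl carbon.
- HCl in MeOH removes the acetal to give the B3 phenol F7. Its hydroxyl para to the aldehyde allows a Dakin oxidation (H2O2, NaOH), which spares the olefins and gives the hydroquinone acid F8.
- Carbodiimide lactonisation under dilution closes the seven-membered ring to 24.

**Step 7.** The phenoxide may add to the neighbouring chloroalkyne or ynol ether, n-BuLi may lithiate the ring next to the acetal, or the hindered phenoxide may be acylated too slowly. The fallback isolates a protected alkyne, sets out from 9 and returns at 16. Silylation (t-BuMe2SiCl, imidazole) gives tert-butyl({6-{[(E)-1,2-dichloroethenyl]oxy}-8-(methoxymethoxy)-2,2-dimethyl-2H-chromen-5-yl}oxy)dimethylsilane F9. n-BuLi (2.2 equiv) and then water give tert-butyl{[6-(ethynyloxy)-8-(methoxymethoxy)-2,2-dimethyl-2H-chromen-5-yl]oxy}dimethylsilane F10. n-Bu4NF at −78 °C in the presence of 15 releases and acylates the phenoxide.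

**Step 5.** The hydroarylation may stall on this ring, which is crowded on both sides of the reacting carbon, or the catalyst may be consumed by the free phenol. The fallback is thermal, sets out from 8 and returns at 9. Acetylation (Ac2O, pyridine) gives the acetate of 8, F11. Heating in xylene at 140 °C (propargyl Claisen rearrangement, with the acetate preventing closure onto the wrong oxygen) gives the acetate of 9, F12. K2CO3 in MeOH returns 9.

**Step 12.** The gold-activated alkyne may be intercepted by the neighbouring prenyl olefin, or ring A, which carries the lactone carbonyl para to the ether, may be too poor a nucleophile. The fallback is a direct annulation from 21 to 23 that bypasses 22: 3-methylbut-2-enal, PhB(OH)2, AcOH, toluene, reflux. This is a boron-templated, ortho-specific condensation followed by oxa-6π closure, and it is free of amines, so the lactone is not at risk. It makes no new compound (F0).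

**Step 13.** Acid-induced cyclisation of the prenyl group onto the freed A2 hydroxyl, hydrochlorination of a chromene, or incomplete cleavage of the ethyl ether could occur. The fallback stages the deprotection without BCl3, sets out from 23 and returns at 24. Dilute HCl in MeOH–THF removes only the acetal to give A2-O-ethyl garcinisidone D F13. MgI2·OEt2 in toluene at 80 °C then removes the ethyl group by iodide attack at the magnesium chelate of the lactone carbonyl.

## Further compounds

F1 | step 9 | 6-hydroxy-8-(methoxymethoxy)-2,2-dimethyl-2H-chromene-5-carbaldehyde | O=Cc1c(O)cc(OCOC)c2OC(C)(C)C=Cc12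
F2 | step 9 | methyl 2-bromo-4,6-dihydroxybenzoate | COC(=O)c1c(Br)cc(O)cc1O
F3 | step 9 | methyl 6-bromo-2,4-dihydroxy-3-(3-methylbut-2-en-1-yl)benzoate | COC(=O)c1c(Br)cc(O)c(CC=C(C)C)c1O
F4 | step 9 | methyl 5-bromo-7-hydroxy-2,2-dimethyl-8-(3-methylbut-2-en-1-yl)-2H-chromene-6-carboxylate | COC(=O)c1c(Br)c2C=CC(C)(C)Oc2c(CC=C(C)C)c1O
F5 | step 9 | 5-bromo-7-hydroxy-2,2-dimethyl-8-(3-methylbut-2-en-1-yl)-2H-chromene-6-carboxylic acid | OC(=O)c1c(Br)c2C=CC(C)(C)Oc2c(CC=C(C)C)c1O
F6 | step 9 | 5-{[5-formyl-8-(methoxymethoxy)-2,2-dimethyl-2H-chromen-6-yl]oxy}-7-hydroxy-2,2-dimethyl-8-(3-methylbut-2-en-1-yl)-2H-chromene-6-carboxylic acid | OC(=O)c1c(Oc2cc(OCOC)c3OC(C)(C)C=Cc3c2C=O)c2C=CC(C)(C)Oc2c(CC=C(C)C)c1O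
F7 | step 9 | 5-[(5-formyl-8-hydroxy-2,2-dimethyl-2H-chromen-6-yl)oxy]-7-hydroxy-2,2-dimethyl-8-(3-methylbut-2-en-1-yl)-2H-chromene-6-carboxylic acid | OC(=O)c1c(Oc2cc(O)c3OC(C)(C)C=Cc3c2C=O)c2C=CC(C)(C)Oc2c(CC=C(C)C)c1O
F8 | step 9 | 5-[(5,8-dihydroxy-2,2-dimethyl-2H-chromen-6-yl)oxy]-7-hydroxy-2,2-dimethyl-8-(3-methylbut-2-en-1-yl)-2H-chromene-6-carboxylic acid | OC(=O)c1c(Oc2cc(O)c3OC(C)(C)C=Cc3c2O)c2C=CC(C)(C)Oc2c(CC=C(C)C)c1O
F9 | step 7 | tert-butyl({6-{[(E)-1,2-dichloroethenyl]oxy}-8-(methoxymethoxy)-2,2-dimethyl-2H-chromen-5-yl}oxy)dimethylsilane | CC(C)(C)[Si](C)(C)Oc1c2C=CC(C)(C)Oc2c(OCOC)cc1O/C(Cl)=C\Cl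
F10 | step 7 | tert-butyl{[6-(ethynyloxy)-8-(methoxymethoxy)-2,2-dimethyl-2H-chromen-5-yl]oxy}dimethylsilane | CC(C)(C)[Si](C)(C)Oc1c2C=CC(C)(C)Oc2c(OCOC)cc1OC#C
F11 | step 5 | 2-{[(E)-1,2-dichloroethenyl]oxy}-4-(methoxymethoxy)-5-[(2-methylbut-3-yn-2-yl)oxy]phenyl acetate | CC(=O)Oc1cc(OC(C)(C)C#C)c(OCOC)cc1O/C(Cl)=C\Cl
F12 | step 5 | 6-{[(E)-1,2-dichloroethenyl]oxy}-8-(methoxymethoxy)-2,2-dimethyl-2H-chromen-5-yl acetate | CC(=O)Oc1c2C=CC(C)(C)Oc2c(OCOC)cc1O/C(Cl)=C\Cl
F0 | step 12 | none | none
F13 | step 13 | A2-O-ethyl garcinisidone D | CC(C)=CCc1c(OCC)c2c(c3c1OC(C)(C)C=C3)Oc1cc(O)c3c(c1OC2=O)C=CC(C)(C)O3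
A1 | alternative 1 | 4-hydroxy-4-(2-aryloxyethenyl)cyclobutenone fused to a 2,2-dimethyldihydropyran, aryl being complete ring A as methyl ester and methoxymethyl ether | O=C1C2=C(OC(C)(C)CC2)C1(O)C=COc1c(C(=O)OC)c(OCOC)c(CC=C(C)C)c2OC(C)(C)C=Cc12
A2 | alternative 1 | diaryl ether with ring B as a chroman hydroquinone | Oc1cc(Oc2c(C(=O)OC)c(OCOC)c(CC=C(C)C)c3OC(C)(C)C=Cc23)c(O)c2CCC(C)(C)Oc12
A3 | alternative 2 | depsidone with free A2, A6 and B4 hydroxyls, A1 3-methylbut-2-enyl and B3 methoxymethoxy | CC(C)=CCc1c(O)c2c(cc1O)Oc1cc(OCOC)c(O)cc1OC2=O
A4 | alternative 2 | B3-O-(methoxymethyl) garcinisidone D | CC(C)=CCc1c(O)c2c(c3c1OC(C)(C)C=C3)Oc1cc(OCOC)c3c(c1OC2=O)C=CC(C)(C)O3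
A5 | alternative 3 | 7-(methoxymethoxy)-2,2-dimethyl-8-(3-methylbut-2-en-1-yl)-6-(trimethylsilyl)-2H-chromen-5-yl trifluoromethanesulfonate | C[Si](C)(C)c1c(OCOC)c(CC=C(C)C)c2OC(C)(C)C=Cc2c1OS(=O)(=O)C(F)(F)F
A6 | alternative 3 | 5,8-bis(methoxymethoxy)-2,2-dimethyl-2H-chromen-6-ol | Oc1cc(OCOC)c2OC(C)(C)C=Cc2c1OCOC
A7 | alternative 3 | 5-{[5,8-bis(methoxymethoxy)-2,2-dimethyl-2H-chromen-6-yl]oxy}-7-(methoxymethoxy)-2,2-dimethyl-8-(3-methylbut-2-en-1-yl)-2H-chromene-6-carboxylic acid | OC(=O)c1c(OCOC)c(CC=C(C)C)c2OC(C)(C)C=Cc2c1Oc1cc(OCOC)c2OC(C)(C)C=Cc2c1OCOC
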